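**Retrosynthetic overview**
1. The dienyl butenolide is made last, by Pd/Cu coupling–lactonisation of (Z)-3-iodobut-2-enoic acid with a terminal (E)-enyne; the enyne comes from Zr-catalysed carboalumination of a butynyl arm on C9.
2. Ring B is formed by the key step, a one-carbon ring expansion: a 2-methylcyclopentanone silyl enol ether is cyclopropanated and opened by vanadium/O2 radical β-scission, which inserts C7, places the C6 ketone and sets 8α-OH; SmI2 then gives 6α-OH.
3. C4 (CH3/CH2OH) and the trans ring fusion come from a new photocatalytic hydroxymethylation of a tetrasubstituted enone with methanol; ring A comes from 1,4-addition of a 4-oxopentyl unit and aldol condensation.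
4. C9 is set by Cu-catalysed asymmetric conjugate addition to 2-methylcyclopent-2-enone; C10 by two cuprate additions anti to the C9 arm.
5. Ring order: cyclopentanone (future ring B) → ring A → ring expansion to ring B → butenolide.

Assumption: (Z)-3-iodobut-2-enoic acid (7 non-hydrogen atoms) is bought as such.
Labels: C1–C18 are the labdane-type locants of the target decalin (C4 bears CH3 and C18H2OH, C6 and C8 bear OH, C9 the side chain, C10 the angular CH3); β is the face of the C10 methyl.

**Route**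

Step 1
Reactants: 1 4-bromobut-1-yne
Product: 2 (4-bromobut-1-yn-1-yl)trimethylsilane
Conditions: TMSOTf, Et3N, Zn(OTf)2 (10 mol%), CH2Cl2, 23 °C
Reagents that add atoms: trimethylsilyl trifluoromethanesulfonate, C[Si](C)(C)OS(=O)(=O)C(F)(F)F
Why: Zinc-catalysed C-silylation of the terminal alkyne (zinc acetylide trapped by TMSOTf) masks the acidic C–H so that a Grignard reagent can be made from the bromide; no stereocentre is involved.

Step 2
Reactants: 2 (4-bromobut-1-yn-1-yl)trimethylsilane; 3 2-methylcyclopent-2-en-1-one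
Product: 5 (2S,3R)-2-methyl-3-[4-(trimethylsilyl)but-3-yn-1-yl]cyclopentan-1-one, via Grignard reagent 4 (not isolated)
Conditions: Mg, Et2O, 35 °C; then 3, Cu(OTf)2 (3 mol%), chiral C2-symmetric imidazolinium chloride (NHC precursor, 4 mol%, enantiomer giving 3R), Et2O, 0 °C; aq NH4Cl
Reagents that add atoms: none
Why: Copper–NHC-catalysed asymmetric conjugate addition of a Grignard reagent to an α-substituted cyclopentenone sets C9 by catalyst control, protonation gives the 2,3-trans ketone, and the C8 methyl configuration is irrelevant because it is erased in step 9.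

Step 3
Reactants: 5 (2S,3R)-2-methyl-3-[4-(trimethylsilyl)but-3-yn-1-yl]cyclopentan-1-one
Product: 6 (4R,5S)-5-methyl-4-[4-(trimethylsilyl)but-3-yn-1-yl]cyclopent-2-en-1-one
Conditions: LiN(iPr)2, THF, −78 °C; then PhS(Cl)=NtBu, −78 °C
Reagents that add atoms: none
Why: Kinetic deprotonation at the unsubstituted α-CH2 (C5) followed by Mukaiyama dehydrogenation of the lithium enolate (S-attack, then syn-elimination of the sulfenamide) gives the C5=C10 enone regiospecifically without touching C9.

Step 4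
Reactants: 6 (4R,5S)-5-methyl-4-[4-(trimethylsilyl)but-3-yn-1-yl]cyclopent-2-en-1-one
Product: 7 (4S,5S)-3,5-dimethyl-4-[4-(trimethylsilyl)but-3-yn-1-yl]cyclopent-2-en-1-one
Conditions: Me2CuLi (MeLi, CuI), Et2O, −78 °C; then PhS(Cl)=NtBu, THF, −78 → 0 °C
Reagents that add atoms: lithium dimethylcuprate, [Li+].C[Cu-]C
Why: Cuprate 1,4-addition trans to the C9 arm and the same one-pot sulfinimidoyl chloride dehydrogenation of the resulting enolate re-form the enone, now carrying the future C10 methyl on its β-carbon (the transient C10 centre is destroyed).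

Step 5
Reactants: 8 5-chloropentan-2-one
Product: 9 2-(3-chloropropyl)-2-methyl-1,3-dioxolane
Conditions: HOCH2CH2OH, TsOH (cat.), PhMe, reflux (Dean–Stark)
Reagents that add atoms: ethane-1,2-diol, OCCO
Why: Acid-catalysed ketalisation protects the ketone so that the chloride can be turned into a Grignard reagent.

Step 6
Reactants: 7 (4S,5S)-3,5-dimethyl-4-[4-(trimethylsilyl)but-3-yn-1-yl]cyclopent-2-en-1-one; 9 2-(3-chloropropyl)-2-methyl-1,3-dioxolane
Product: 12 (2S,3S,4S)-3-(but-3-yn-1-yl)-2,4-dimethyl-4-[3-(2-methyl-1,3-dioxolan-2-yl)propyl]cyclopentan-1-one, via Grignard reagent 10 (not isolated), via silyl enol ether 11 (not isolated)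
Conditions: Mg, THF, 60 °C; then 7, CuBr·SMe2 (20 mol%), TMSCl, HMPA, THF, −78 → −30 °C; then K2CO3 (cat.), MeOH, 23 °C
Reagents that add atoms: none
Why: TMSCl/HMPA-accelerated copper-catalysed Grignard 1,4-addition to the β,β-disubstituted enone occurs anti to the adjacent C9 arm and so creates the C10 quaternary centre with CH3 cis to that arm as in the target, and methanolysis then cleaves both the silyl enol ether and the alkynyl silane.

Step 7
Reactants: 12 (2S,3S,4S)-3-(but-3-yn-1-yl)-2,4-dimethyl-4-[3-(2-methyl-1,3-dioxolan-2-yl)propyl]cyclopentan-1-one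
Product: 14 (2S,3S,3aR)-3-(but-3-yn-1-yl)-2,3a,7-trimethyl-2,3,3a,4,5,6-hexahydro-1H-inden-1-one, via diketone 13 (not isolated)
Conditions: TsOH·H2O (20 mol%), PhMe, 110 °C (Dean–Stark)
Reagents that add atoms: none
Why: Acid unmasks the methyl ketone and drives an intramolecular aldol condensation of the C5 methylene onto the C4 carbonyl, the only mode that closes a six-membered ring and can dehydrate, giving ring A as a pulegone-like tetrasubstituted enone.

Step 8
Reactants: 14 (2S,3S,3aR)-3-(but-3-yn-1-yl)-2,3a,7-trimethyl-2,3,3a,4,5,6-hexahydro-1H-inden-1-one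
Product: 15 (2S,3S,3aR,7R,7aR)-3-(but-3-yn-1-yl)-7-(hydroxymethyl)-2,3a,7-trimethyloctahydro-1H-inden-1-one
Conditions: (nBu4N)4[W10O32] (2 mol%), MeOH/MeCN 1:1, 390 nm LEDs, N2, 25 °C
Reagents that add atoms: methanol, CO
Why: Proposed new method: decatungstate-photocatalysed Giese-type hydroxymethylation of a fully substituted cyclic enone with methanol, in which excited [W10O32]4− abstracts H from CH3OH, the small nucleophilic •CH2OH radical adds irreversibly to C4 on the α-face (anti to the 1,3-related angular C10 methyl) and back hydrogen transfer from the bulky reduced cluster to the C5 α-keto radical also comes from the α-face (both β-flanks carry methyls), so the C4 quaternary centre (CH2OH α, CH3 β) and the trans ring fusion (5α-H) are set together; the closest known chemistry is the decatungstate- or benzophenone-mediated photoaddition of alcohols and 1,3-dioxolane to unhindered enones and acrylates, which has not been shown to build a quaternary stereocentre on a tetrasubstituted enone.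

Step 9
Reactants: 15 (2S,3S,3aR,7R,7aR)-3-(but-3-yn-1-yl)-7-(hydroxymethyl)-2,3a,7-trimethyloctahydro-1H-inden-1-one
Product: 16 bis-trimethylsilyl derivative of 15 (C6=C8 silyl enol ether and 18-O-silyl ether)
Conditions: TMSOTf, Et3N, CH2Cl2, 0 °C
Reagents that add atoms: trimethylsilyl trifluoromethanesulfonate, C[Si](C)(C)OS(=O)(=O)C(F)(F)F
Why: Soft enolisation can only go towards C8 because the C5–H is buried between two quaternary carbons, so the tetrasubstituted silyl enol ether forms regiospecifically (erasing the C8 centre) while the primary alcohol is silylated and the terminal alkyne is left alone.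

Step 10
Reactants: 16 bis-trimethylsilyl derivative of 15
Product: 17 siloxycyclopropane (C7 methylene bridging C6 and C8 on the α-face)
Conditions: Et2Zn, CH2I2, CH2Cl2, 0 °C
Reagents that add atoms: diiodomethane, ICI
Why: Furukawa-modified Simmons–Smith cyclopropanation attacks the electron-rich silyl enol ether far faster than the alkyne and installs C7, and the two new cyclopropane centres are lost again in step 11.

Step 11
Reactants: 17 siloxycyclopropane
Product: 19 9β-(but-3-yn-1-yl)-8α,18-dihydroxy-8β-methyl-5α-decalin-6-one (4β,10β-dimethyl), via hydroperoxide 18 (not isolated)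
Conditions: VO(acac)2 (10 mol%), O2 (1 atm), EtOH, 23 °C; then PPh3
Reagents that add atoms: dioxygen, O=O
Why: Key ring expansion of the Saegusa–Ito type in its aerobic variant: ethanolysis and vanadium-mediated oxidation give the cyclopropyloxy radical, β-scission of the internal C6–C8 bond (reversible and funnelling to the tertiary radical) enlarges the cyclopentane to the cyclohexanone, O2 traps the C8 radical on the equatorial α-face because the β-face is blocked by the 1,3-diaxial C10 methyl, and PPh3 reduces the hydroperoxide, so ring B, the C6 carbonyl and the 8α-OH/8β-CH3 centre are formed together.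

Step 12
Reactants: 19 9β-(but-3-yn-1-yl)-8α,18-dihydroxy-8β-methyl-5α-decalin-6-one
Product: 20 9β-(but-3-yn-1-yl)-5α-decalin-6α,8α,18-triol
Conditions: SmI2, H2O, Et3N, THF, 23 °C
Reagents that add atoms: none
Why: Single-electron (dissolving-metal-type) ketone reduction is governed by product stability and gives the equatorial 6α-alcohol (the axial 6β position is crowded by the 4β, 8β and 10β methyls), whereas hydride reagents would attack from the α-face; the alkyne is untouched.

Step 13
Reactants: 20 9β-(but-3-yn-1-yl)-5α-decalin-6α,8α,18-triol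
Product: 22 9β-[(3E)-4-iodo-3-methylbut-3-en-1-yl]-5α-decalin-6α,8α,18-triol, via alkenylalane 21 (not isolated)
Conditions: Me3Al, Cp2ZrCl2 (25 mol%), CH2Cl2, 0 → 23 °C; then I2, THF, −30 °C
Reagents that add atoms: trimethylaluminium, C[Al](C)C; iodine, II
Why: Negishi zirconium-catalysed carboalumination adds CH3 and Al syn across the terminal alkyne with CH3 on the internal carbon (the hydroxyls ride as aluminium alkoxides), and iodinolysis with retention fixes the (E)-C13=C14 geometry.

Step 14
Reactants: 22 9β-[(3E)-4-iodo-3-methylbut-3-en-1-yl]-5α-decalin-6α,8α,18-triol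
Product: 24 9β-[(3E)-3-methylhex-3-en-5-yn-1-yl]-5α-decalin-6α,8α,18-triol, via silyl enyne 23 (not isolated)
Conditions: HC≡CSiMe3, Pd(PPh3)2Cl2 (3 mol%), CuI (5 mol%), Et3N, THF, 23 °C; then K2CO3 (cat.), MeOH
Reagents that add atoms: ethynyltrimethylsilane, C#C[Si](C)(C)C
Why: Sonogashira coupling of the vinyl iodide proceeds with retention of alkene geometry and tolerates the free triol, and methanolysis of the C–Si bond releases the terminal (E)-enyne.

Step 15
Reactants: 24 9β-[(3E)-3-methylhex-3-en-5-yn-1-yl]-5α-decalin-6α,8α,18-triol; 25 (Z)-3-iodobut-2-enoic acid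
Product: 27 CNP0126806.1 (target), via enynoic acid 26 (not isolated)
Conditions: 25, Pd(PPh3)4 (5 mol%), CuI (10 mol%), Et3N, MeCN, 23 °C
Reagents that add atoms: none
Why: Tandem Sonogashira coupling/5-exo-dig lactonisation: the (2Z)-enynoic acid formed in the flask cyclises by anti addition of the carboxylate oxygen and hydrogen across the alkyne, giving the (Z)-γ-alkylidene butenolide with the side chain cis to the ring oxygen and the 4-methyl group supplied by 25.

**Compound list**

1 | 4-bromobut-1-yne | C#CCCBr | starting material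
2 | (4-bromobut-1-yn-1-yl)trimethylsilane | C[Si](C)(C)C#CCCBr | intermediate
3 | 2-methylcyclopent-2-en-1-one | CC1=CCCC1=O | starting material
4 | [4-(trimethylsilyl)but-3-yn-1-yl]magnesium bromide | C[Si](C)(C)C#CCC[Mg]Br | intermediate
5 | (2S,3R)-2-methyl-3-[4-(trimethylsilyl)but-3-yn-1-yl]cyclopentan-1-one (2,3-trans) | C[Si](C)(C)C#CCC[C@@H]1CCC(=O)[C@H]1C | intermediate
6 | (4R,5S)-5-methyl-4-[4-(trimethylsilyl)but-3-yn-1-yl]cyclopent-2-en-1-one | C[Si](C)(C)C#CCC[C@@H]1C=CC(=O)[C@H]1C | intermediate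
7 | (4S,5S)-3,5-dimethyl-4-[4-(trimethylsilyl)but-3-yn-1-yl]cyclopent-2-en-1-one | C[Si](C)(C)C#CCC[C@@H]1C(C)=CC(=O)[C@H]1C | intermediate
8 | 5-chloropentan-2-one | CC(=O)CCCCl | starting material
9 | 2-(3-chloropropyl)-2-methyl-1,3-dioxolane | CC1(CCCCl)OCCO1 | intermediate
10 | [3-(2-methyl-1,3-dioxolan-2-yl)propyl]magnesium chloride | CC1(CCC[Mg]Cl)OCCO1 | intermediate
11 | trimethylsilyl enol ether (C5=C6) of the 1,4-adduct, alkyne still C-silylated | C[Si](C)(C)C#CCC[C@@H]1[C@@](C)(CCCC2(C)OCCO2)C=C(O[Si](C)(C)C)[C@H]1C | intermediate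
12 | (2S,3S,4S)-3-(but-3-yn-1-yl)-2,4-dimethyl-4-[3-(2-methyl-1,3-dioxolan-2-yl)propyl]cyclopentan-1-one | C#CCC[C@@H]1[C@@](C)(CCCC2(C)OCCO2)CC(=O)[C@H]1C | intermediate
13 | (2S,3S,4S)-3-(but-3-yn-1-yl)-2,4-dimethyl-4-(4-oxopentyl)cyclopentan-1-one | C#CCC[C@@H]1[C@@](C)(CCCC(C)=O)CC(=O)[C@H]1C | intermediate
14 | (2S,3S,3aR)-3-(but-3-yn-1-yl)-2,3a,7-trimethyl-2,3,3a,4,5,6-hexahydro-1H-inden-1-one | C#CCC[C@@H]1[C@@]2(C)CCCC(C)=C2C(=O)[C@H]1C | intermediate
15 | (2S,3S,3aR,7R,7aR)-3-(but-3-yn-1-yl)-7-(hydroxymethyl)-2,3a,7-trimethyloctahydro-1H-inden-1-one (trans-fused; CH2OH trans to the angular CH3) | C#CCC[C@@H]1[C@@]2(C)CCC[C@@](C)(CO)[C@@H]2C(=O)[C@H]1C | intermediate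
16 | bis-trimethylsilyl derivative of 15: C6=C8 trimethylsilyl enol ether, 18-O-trimethylsilyl ether | C#CCC[C@@H]1[C@@]2(C)CCC[C@@](C)(CO[Si](C)(C)C)[C@@H]2C(O[Si](C)(C)C)=C1C | intermediate
17 | siloxycyclopropane: CH2 (C7) added across C6=C8 of 16 on the α-face | C#CCC[C@@H]1[C@@]2(C)CCC[C@@](C)(CO[Si](C)(C)C)[C@@H]2[C@@]3(O[Si](C)(C)C)C[C@@]13C | intermediate
18 | 9β-(but-3-yn-1-yl)-8α-hydroperoxy-18-hydroxy-4β,8β,10β-trimethyl-5α-decalin-6-one | C#CCC[C@@H]1[C@@]2(C)CCC[C@@](C)(CO)[C@@H]2C(=O)C[C@@]1(C)OO | intermediate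
19 | 9β-(but-3-yn-1-yl)-8α,18-dihydroxy-4β,8β,10β-trimethyl-5α-decalin-6-one | C#CCC[C@@H]1[C@@]2(C)CCC[C@@](C)(CO)[C@@H]2C(=O)C[C@@]1(C)O | intermediate
20 | 9β-(but-3-yn-1-yl)-4β,8β,10β-trimethyl-5α-decalin-6α,8α,18-triol | C#CCC[C@@H]1[C@@]2(C)CCC[C@@](C)(CO)[C@@H]2[C@@H](O)C[C@@]1(C)O | intermediate
21 | (E)-alkenyl(dimethyl)alane of 20 (CH3 on C13, Al on C14; hydroxyls as O–AlMe2) | C[Al](C)/C=C(\C)CC[C@@H]1[C@@]2(C)CCC[C@@](C)(CO[Al](C)C)[C@@H]2[C@@H](O[Al](C)C)C[C@@]1(C)O[Al](C)C | intermediate
22 | 9β-[(3E)-4-iodo-3-methylbut-3-en-1-yl]-4β,8β,10β-trimethyl-5α-decalin-6α,8α,18-triol | I/C=C(\C)CC[C@@H]1[C@@]2(C)CCC[C@@](C)(CO)[C@@H]2[C@@H](O)C[C@@]1(C)O | intermediate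
23 | 9β-[(3E)-3-methyl-6-(trimethylsilyl)hex-3-en-5-yn-1-yl]-4β,8β,10β-trimethyl-5α-decalin-6α,8α,18-triol | C[Si](C)(C)C#C/C=C(\C)CC[C@@H]1[C@@]2(C)CCC[C@@](C)(CO)[C@@H]2[C@@H](O)C[C@@]1(C)O | intermediate
24 | 9β-[(3E)-3-methylhex-3-en-5-yn-1-yl]-4β,8β,10β-trimethyl-5α-decalin-6α,8α,18-triol | C#C/C=C(\C)CC[C@@H]1[C@@]2(C)CCC[C@@](C)(CO)[C@@H]2[C@@H](O)C[C@@]1(C)O | intermediate
25 | (Z)-3-iodobut-2-enoic acid | C/C(I)=C/C(O)=O | starting material
26 | (2Z,6E)-3,7-dimethyl-9-(6α,8α,18-trihydroxy-4β,8β,10β-trimethyl-5α-decalin-9β-yl)nona-2,6-dien-4-ynoic acid | OC(=O)/C=C(/C)C#C/C=C(\C)CC[C@@H]1[C@@]2(C)CCC[C@@](C)(CO)[C@@H]2[C@@H](O)C[C@@]1(C)O | intermediate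
27 | CNP0126806.1: (5Z)-4-methyl-5-[(2E)-3-methyl-5-(6α,8α,18-trihydroxy-4β,8β,10β-trimethyl-5α-decalin-9β-yl)pent-2-en-1-ylidene]furan-2(5H)-one | CC1=CC(=O)O/C1=C\C=C(/C)CC[C@@H]1[C@@]2(C)CCC[C@@](C)(CO)[C@@H]2[C@@H](O)C[C@@]1(C)O | target

**Step count and risks**

Total step count: 15. Longest linear sequence: 14 (steps 1–4 and 6–15; step 5 is a side branch).

Steps most likely to fail:

Step 8 (new hydroxymethylation). The radical addition to the hindered tetrasubstituted enone may be slow, the primary alcohol product may be over-oxidised, or the C5 hydrogen may be delivered from the wrong face. The fallback sets out from 14 and comes back at 15 and uses known chemistry. Copper-mediated conjugate addition of the hydroxymethyl-anion equivalent (iPrO)Me2SiCH2MgCl (CuI, TMSCl, THF, −40 °C; pulegone-type enones accept organocopper reagents), again anti to the angular methyl, gives the 7-{[dimethyl(propan-2-yloxy)silyl]methyl} ketone F1. Tamao–Fleming oxidation (H2O2, KF, KHCO3, THF/MeOH) then converts C–Si into C–OH and returns 15.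

Step 11 (ring expansion with O2 capture). The primary radical from external-bond cleavage may be trapped before it rearranges, or O2 may add to C8 with low facial selectivity. The fallback sets out from 17 and comes back at 19. The classical Saegusa–Ito protocol (FeCl3, DMF, 0 °C) gives the ring-expanded 8-chloro-6-oxo decalin F2, and NaOAc in MeOH eliminates HCl to the 8-methyl-7-en-6-one F3. Weitz–Scheffer epoxidation (H2O2, NaOH, MeOH), anti to the C10 methyl, gives the 7α,8α-epoxy-6-ketone F4. SmI2 (THF/MeOH, −90 °C) cleaves the C7–O bond reductively and delivers the 8α-hydroxy ketone 19.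

Step 12 (C6 configuration). The SmI2 reduction may give a mixture containing the axial alcohol. The fallback sets out from 19 and comes back at 20. NaBH4 (MeOH, 0 °C) attacks from the open α-face and gives the axial 6β-alcohol F5. A Meerwein–Ponndorf–Verley/Oppenauer equilibration (Al(OiPr)3, iPrOH, trace acetone, 80 °C) then epimerises this strongly 1,3-diaxially strained carbinol to the equatorial 6α-alcohol 20.

Further compounds
F1 | step 8 | 3-(but-3-yn-1-yl)-7-{[dimethyl(propan-2-yloxy)silyl]methyl}-2,3a,7-trimethyloctahydro-1H-inden-1-one (silylmethyl α, trans-fused) | C#CCC[C@@H]1[C@@]2(C)CCC[C@@](C)(C[Si](C)(C)OC(C)C)[C@@H]2C(=O)[C@H]1C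
F2 | step 11 | 9β-(but-3-yn-1-yl)-8-chloro-18-hydroxy-4β,8,10β-trimethyl-5α-decalin-6-one (C8 epimers) | C#CCC[C@@H]1[C@@]2(C)CCC[C@@](C)(CO)[C@@H]2C(=O)CC1(C)Cl
F3 | step 11 | 9β-(but-3-yn-1-yl)-18-hydroxy-4β,8,10β-trimethyl-5α-decal-7-en-6-one | C#CCC[C@@H]1[C@@]2(C)CCC[C@@](C)(CO)[C@@H]2C(=O)C=C1C
F4 | step 11 | 9β-(but-3-yn-1-yl)-7α,8α-epoxy-18-hydroxy-4β,8β,10β-trimethyl-5α-decalin-6-one | C#CCC[C@@H]1[C@@]2(C)CCC[C@@](C)(CO)[C@@H]2C(=O)[C@H]3O[C@@]13C
F5 | step 12 | 9β-(but-3-yn-1-yl)-4β,8β,10β-trimethyl-5α-decalin-6β,8α,18-triol (6-epimer of 20) | C#CCC[C@@H]1[C@@]2(C)CCC[C@@](C)(CO)[C@@H]2[C@H](O)C[C@@]1(C)O
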